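The cyclohexenedione ring is cut at C3a–C7a and C4–C5 (benzofuran numbering). The key step exploits the vicinal oxygens O1 (dihydrofuran ring) and the side-chain tertiary hydroxyl: before the step they carry C4 and C7a as a γ-lactone and a tethered β-methoxyenoate ester. One base treatment then transposes both acyl groups from oxygen to carbon: the lactone enolate (C3a) captures the ester carbonyl by intramolecular delivery, fixing the quaternary centre, and the dienolate of the new enone (C5) closes onto the lactone carbonyl. The precursor is an ester-lactone without any carbocycle; the released secondary alkoxide later closes the dihydrofuran.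

Key step: step 7

Assumption: 5-methylhex-4-enoic acid, methyl 4-methyl-3-oxopentanoate and (2R)-2-methylbutanoic acid are taken as purchasable; the enoate geometry in 8–12 is drawn E but is of no consequence, because it is erased when the dienolate forms in the key step.

Step 1
Reactants: 1 geraniol
Product: 2 [(2S,3S)-3-methyl-3-(4-methylpent-3-en-1-yl)oxiran-2-yl]methanol ((2S,3S)-2,3-epoxygeraniol)
Conditions: Ti(OiPr)4 (5 mol %), L-(+)-diethyl tartrate (7.5 mol %), tBuOOH (2 equiv, decane), 4 Å MS, CH2Cl2, −20 °C
Reagents that add atoms: tert-butyl hydroperoxide, CC(C)(C)OO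
Why: Katsuki–Sharpless asymmetric epoxidation, in which the allylic hydroxyl confines the reaction to the 2,3-alkene and the L-(+)-tartrate complex should deliver oxygen to give the (2S,3S)-epoxide, the source of both side-chain stereocentres.

Step 2
Reactants: 2 (2S,3S)-2,3-epoxygeraniol
Product: 3 (2R,3S)-2-(iodomethyl)-3-methyl-3-(4-methylpent-3-en-1-yl)oxirane (the primary iodide of 2; the descriptor change is formal)
Conditions: I2, PPh3, imidazole, Et2O–MeCN (3:1), 0 °C
Reagents that add atoms: iodine, II
Why: Appel-type iodination of the primary alcohol under buffered neutral conditions, which should leave the trisubstituted epoxide and both stereocentres untouched.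

Step 3
Reactants: 3 epoxy iodide; 4 5-methylhex-4-enoic acid
Product: 6 (5R)-5-[(2S)-2-hydroxy-6-methylhept-5-en-2-yl]-3-(3-methylbut-2-en-1-yl)oxolan-2-one (C3 epimers), via epoxy acid 5 (not isolated)
Conditions: 4, LiN(iPr)2 (2.1 equiv), THF–DMPU, 0 °C; 3, −78 °C → rt; cold 1 M HCl; then camphorsulfonic acid (5 mol %), CH2Cl2, 0 °C → rt
Reagents that add atoms: none
Why: α-Alkylation of the carboxylic acid dianion at the primary iodide, then acid-catalysed 5-exo-tet epoxide-opening lactonization at the secondary epoxide carbon with inversion (giving 5R) while the tertiary C–O bond is retained (2S carbinol); the α-centre forms as a mixture that is erased in the key step.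

Step 4
Reactants: 7 methyl 4-methyl-3-oxopentanoate
Product: 8 methyl (2E)-3-methoxy-4-methylpent-2-enoate
Conditions: HC(OMe)3, H2SO4 (cat.), MeOH, 50 °C; distillation
Reagents that add atoms: trimethyl orthoformate, COC(OC)OC
Why: Acid-catalysed enol ether formation from a β-keto ester with an orthoformate, which should give the conjugated β-methoxy enoate as the thermodynamic product.

Step 5
Reactants: 8 methyl (2E)-3-methoxy-4-methylpent-2-enoate
Product: 9 (2E)-3-methoxy-4-methylpent-2-enoic acid
Conditions: KOH, MeOH–H2O, 60 °C; then 1 M HCl to pH 4, 0 °C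
Reagents that add atoms: potassium hydroxide, [K+].[OH-]
Why: Ester saponification, to which the vinylogous-carbonate enol ether is inert; cold, mild acidification should spare the enol ether.

Step 6
Reactants: 9 (2E)-3-methoxy-4-methylpent-2-enoic acid; 6 hydroxy lactone
Product: 11 (2S)-6-methyl-2-[(2R)-4-(3-methylbut-2-en-1-yl)-5-oxooxolan-2-yl]hept-5-en-2-yl (2E)-3-methoxy-4-methylpent-2-enoate (ester-lactone), via acid chloride 10 (not isolated)
Conditions: 9, (COCl)2, DMF (cat.), CH2Cl2, 0 °C → rt, evaporate; then 6, DMAP, pyridine, CH2Cl2, 0 → 40 °C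
Reagents that add atoms: none
Why: Acid chloride formation followed by DMAP-catalysed acylation of the tertiary alcohol through the acylpyridinium ion; the base-free, non-alkoxide conditions should avoid lactone enolization and translactonization.

Step 7
Reactants: 11 ester-lactone
Product: 13 (2S)-2-[(2R,3S)-2,3-dihydroxy-3,7-dimethyloct-6-en-1-yl]-5-methoxy-4,4-dimethyl-2-(3-methylbut-2-en-1-yl)cyclohex-5-ene-1,3-dione, via C-acyl lactone 12 (not isolated)
Conditions: KN(SiMe3)2 (1.1 equiv), THF (0.02 M), −78 → −20 °C; KN(SiMe3)2 (1.3 equiv), −20 °C → rt; AcOH, −78 °C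
Reagents that add atoms: none
Why: The first equivalent of base forms the lactone enolate, which attacks the tethered tertiary ester carbonyl through a six-membered (bicyclo[3.2.1]-like) transition state and expels the tertiary alkoxide (O→C acyl migration to 12); the second equivalent removes the γ-hydrogen of the resulting β-methoxy enone, and the γ-carbon of the dienolate attacks the lactone carbonyl, which opens to the secondary alkoxide. The closest known reaction types are the Baker–Venkataraman-type intramolecular Claisen acyl transfer and the vinylogous Dieckmann condensation. Only the carbocycle is closed, in a 6-(enolendo)-exo-trig attack on the lactone carbonyl, the five-membered lactone opening in the same event. The quaternary centre is set by the tether: the acyl group can reach only the enolate face syn to the C5 side chain, which places the prenyl group cis to that side chain on the later dihydrofuran (3aS). The step needs the lactone α-hydrogen to be removed before the enoate γ-hydrogen, which the acidity order should secure (the γ-hydrogen becomes acidic only once the acyl group is ketone-bound) and the portionwise base addition reinforces; α- or O-attack of the dienolate would give four-membered rings, so only the γ-closure is open.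

Step 8
Reactants: 13 dihydroxy enone
Product: 14 (2R,3aS)-2-[(2S)-2-hydroxy-6-methylhept-5-en-2-yl]-5,5-dimethyl-3a-(3-methylbut-2-en-1-yl)-3,3a-dihydro-1-benzofuran-4,6(2H,5H)-dione
Conditions: camphorsulfonic acid (10 mol %), CH2Cl2, 0 °C → rt
Reagents that add atoms: none
Why: Acid-catalysed intramolecular vinylogous transesterification, in which the secondary hydroxyl adds 5-exo-trig to the enone carbonyl and dehydration with loss of methanol gives the fused enol ether; the ketone flanked by two quaternary carbons can form only a reversible hemiketal, and the tertiary hydroxyl (six-membered closure at a hindered carbonyl) should be kinetically slower.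

Step 9
Reactants: 15 (2R)-2-methylbutanoic acid
Product: 16 (2R)-2-methylbutanoyl chloride
Conditions: (COCl)2, DMF (cat.), CH2Cl2, 0 °C → rt; careful concentration
Reagents that add atoms: oxalyl chloride, O=C(Cl)C(=O)Cl
Why: Vilsmeier-type acid chloride formation under base-free conditions, which should not touch the α-stereocentre.

Step 10
Reactants: 14 bicyclic dione; 16 (2R)-2-methylbutanoyl chloride
Product: 19 (2R,3aS)-2-[(2S)-2-hydroxy-6-methylhept-5-en-2-yl]-5,5-dimethyl-7-[(2R)-2-methylbutanoyl]-3a-(3-methylbut-2-en-1-yl)-3,3a-dihydro-1-benzofuran-4,6(2H,5H)-dione (target), via silyl ether 17 (not isolated), via acylated silyl ether 18 (not isolated)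
Conditions: lithium 2,2,6,6-tetramethylpiperidide (LiTMP, 1.05 equiv), THF, −78 °C; Me3SiCl (1.1 equiv), −78 → 0 °C; LiTMP (1.2 equiv), −78 °C; inverse addition to 16 (2 equiv), THF, −78 °C; then 10% aq. citric acid–THF, rt
Reagents that add atoms: none
Why: Transient O-silylation, then α-lithiation of the vinylogous ester C7–H (the only acidic C–H, since both flanking ring carbons are quaternary) and C-acylation with the acid chloride; inverse addition at low temperature should suppress enolization of the new ketone, and mild acid removes the labile tertiary trimethylsilyl ether.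

Compound list
1 | geraniol, (2E)-3,7-dimethylocta-2,6-dien-1-ol | CC(C)=CCC/C(C)=C/CO | starting material
2 | [(2S,3S)-3-methyl-3-(4-methylpent-3-en-1-yl)oxiran-2-yl]methanol | OC[C@@H]1O[C@@]1(C)CCC=C(C)C | intermediate
3 | (2R,3S)-2-(iodomethyl)-3-methyl-3-(4-methylpent-3-en-1-yl)oxirane | IC[C@@H]1O[C@@]1(C)CCC=C(C)C | intermediate
4 | 5-methylhex-4-enoic acid | CC(C)=CCCC(=O)O | starting material
5 | 5-methyl-2-{[(2S,3S)-3-methyl-3-(4-methylpent-3-en-1-yl)oxiran-2-yl]methyl}hex-4-enoic acid (C2 epimers) | OC(=O)C(CC=C(C)C)C[C@@H]1O[C@@]1(C)CCC=C(C)C | intermediate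
6 | (5R)-5-[(2S)-2-hydroxy-6-methylhept-5-en-2-yl]-3-(3-methylbut-2-en-1-yl)oxolan-2-one (C3 epimers) | CC(C)=CCC1C[C@@H](OC1=O)[C@@](C)(O)CCC=C(C)C | intermediate
7 | methyl 4-methyl-3-oxopentanoate | COC(=O)CC(=O)C(C)C | starting material
8 | methyl (2E)-3-methoxy-4-methylpent-2-enoate | COC(=O)/C=C(/OC)C(C)C | intermediate
9 | (2E)-3-methoxy-4-methylpent-2-enoic acid | OC(=O)/C=C(/OC)C(C)C | intermediate
10 | (2E)-3-methoxy-4-methylpent-2-enoyl chloride | ClC(=O)/C=C(/OC)C(C)C | intermediate
11 | (2S)-6-methyl-2-[(2R)-4-(3-methylbut-2-en-1-yl)-5-oxooxolan-2-yl]hept-5-en-2-yl (2E)-3-methoxy-4-methylpent-2-enoate | CC(C)=CCC1C[C@@H](OC1=O)[C@@](C)(OC(=O)/C=C(/OC)C(C)C)CCC=C(C)C | intermediate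
12 | (3S,5R)-5-[(2S)-2-hydroxy-6-methylhept-5-en-2-yl]-3-[(2E)-3-methoxy-4-methylpent-2-enoyl]-3-(3-methylbut-2-en-1-yl)oxolan-2-one | CC(C)=CC[C@@]1(C(=O)/C=C(/OC)C(C)C)C[C@@H](OC1=O)[C@@](C)(O)CCC=C(C)C | intermediate
13 | (2S)-2-[(2R,3S)-2,3-dihydroxy-3,7-dimethyloct-6-en-1-yl]-5-methoxy-4,4-dimethyl-2-(3-methylbut-2-en-1-yl)cyclohex-5-ene-1,3-dione | COC1=CC(=O)[C@](CC=C(C)C)(C[C@@H](O)[C@@](C)(O)CCC=C(C)C)C(=O)C1(C)C | intermediate
14 | (2R,3aS)-2-[(2S)-2-hydroxy-6-methylhept-5-en-2-yl]-5,5-dimethyl-3a-(3-methylbut-2-en-1-yl)-3,3a-dihydro-1-benzofuran-4,6(2H,5H)-dione | O=C1C=C2O[C@@H]([C@@](C)(O)CCC=C(C)C)C[C@]2(CC=C(C)C)C(=O)C1(C)C | intermediate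
15 | (2R)-2-methylbutanoic acid | CC[C@@H](C)C(=O)O | starting material
16 | (2R)-2-methylbutanoyl chloride | CC[C@@H](C)C(Cl)=O | intermediate
17 | trimethylsilyl ether of 14 (tertiary O–SiMe3) | O=C1C=C2O[C@@H]([C@@](C)(O[Si](C)(C)C)CCC=C(C)C)C[C@]2(CC=C(C)C)C(=O)C1(C)C | intermediate
18 | 7-[(2R)-2-methylbutanoyl] derivative of 17 | CC[C@@H](C)C(=O)C1=C2O[C@@H]([C@@](C)(O[Si](C)(C)C)CCC=C(C)C)C[C@]2(CC=C(C)C)C(=O)C(C)(C)C1=O | intermediate
19 | (2R,3aS)-2-[(2S)-2-hydroxy-6-methylhept-5-en-2-yl]-5,5-dimethyl-7-[(2R)-2-methylbutanoyl]-3a-(3-methylbut-2-en-1-yl)-3,3a-dihydro-1-benzofuran-4,6(2H,5H)-dione | CC[C@@H](C)C(=O)C1=C2O[C@@H]([C@@](C)(O)CCC=C(C)C)C[C@]2(CC=C(C)C)C(=O)C(C)(C)C1=O | target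

Total steps: 10. Longest linear sequence: 7 steps (1, 2, 3, 6, 7, 8, 10).

Steps most likely to fail

Step 7. The O→C acyl migration may stall, because the vinylogous-carbonate-type ester carbonyl is a weak and hindered electrophile and the enolate may instead decay by intermolecular condensation. The dienolate may also fail to reach the geometry needed for ring closure, or the released alkoxides may reopen the non-enolizable 1,3-diketone by retro-Claisen cleavage. The fallback sets out from 3 and returns at 14; it makes the two ring bonds in separate steps and sets the quaternary centre by alkylation. Iodide 3 would be alkylated with dilithioacetate (AcOH, LiN(iPr)2, THF–DMPU) and the epoxy acid lactonized with camphorsulfonic acid to (5R)-5-[(2S)-2-hydroxy-6-methylhept-5-en-2-yl]oxolan-2-one F1. Triethylsilyl triflate and 2,6-lutidine would give the triethylsilyl ether F2. LiN(iPr)2 (2.2 equiv) followed by acid chloride 10 would give the 3-acyl lactone F3. C-Prenylation (prenyl bromide, K2CO3, acetone) should occur anti to the bulky C5 substituent and give the quaternary lactone F4, the silyl ether of 12. KN(SiMe3)2 would then effect the vinylogous Dieckmann closure to the hydroxy enone F5. Camphorsulfonic acid would close the dihydrofuran to the silylated bicyclic dione F6, and HF·pyridine would remove the silyl group to return 14.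

Step 10. The configuration of the 2-methylbutanoyl centre may erode, either through ketene formation from 16 under the basic vinyllithium or through enolization of the new ketone. O-Acylation may intervene if silylation is incomplete, and the enol ether may migrate to the tertiary oxygen during desilylation. The fallback sets out from 13 and returns at 19; it introduces the acyl group by O→C acyl migration on the free dione, without a carbanion. Diol 13 would be converted with 2-methoxypropene and PPTS at 0 °C into the acetonide F7. LiCl in DMSO at 100 °C would cleave the methyl enol ether to the acetonide-protected trione F8. Acid 15 with DCC and DMAP would give the enol ester and, by DMAP-mediated O→C acyl shift, the 2-acyl trione F9. Aqueous acetic acid would remove the acetonide, after which the secondary hydroxyl should cyclodehydrate onto C7a to give 19.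

Step 8. The tertiary hydroxyl may compete in the ring closure and give the isomeric six-membered enol ether, or acid may equilibrate the two ring sizes. The fallback sets out from 13 and returns at 14; it closes the ring by O-alkylation under basic conditions instead of carbonyl condensation. Selective mesylation of the secondary hydroxyl (MsCl, Et3N, −20 °C) would give the mesylate F10. K2CO3 in MeOH would close the epoxide F11 with inversion at the carbinol carbon. LiCl in DMSO at 100 °C would then unmask the lithium diketonate, whose oxygen at C7a should open the epoxide 5-exo at the secondary carbon with a second inversion, giving 14 with net retention.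

Further compounds
F1 | step 7 | (5R)-5-[(2S)-2-hydroxy-6-methylhept-5-en-2-yl]oxolan-2-one | O=C1CC[C@@H](O1)[C@@](C)(O)CCC=C(C)C
F2 | step 7 | (5R)-5-[(2S)-6-methyl-2-(triethylsilyloxy)hept-5-en-2-yl]oxolan-2-one | O=C1CC[C@@H](O1)[C@@](C)(O[Si](CC)(CC)CC)CCC=C(C)C
F3 | step 7 | (5R)-3-[(2E)-3-methoxy-4-methylpent-2-enoyl]-5-[(2S)-6-methyl-2-(triethylsilyloxy)hept-5-en-2-yl]oxolan-2-one (C3 epimers) | O=C(/C=C(/OC)C(C)C)C1C[C@@H](OC1=O)[C@@](C)(O[Si](CC)(CC)CC)CCC=C(C)C
F4 | step 7 | (3S,5R)-3-[(2E)-3-methoxy-4-methylpent-2-enoyl]-3-(3-methylbut-2-en-1-yl)-5-[(2S)-6-methyl-2-(triethylsilyloxy)hept-5-en-2-yl]oxolan-2-one | CC(C)=CC[C@@]1(C(=O)/C=C(/OC)C(C)C)C[C@@H](OC1=O)[C@@](C)(O[Si](CC)(CC)CC)CCC=C(C)C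
F5 | step 7 | (2S)-2-[(2R,3S)-2-hydroxy-3,7-dimethyl-3-(triethylsilyloxy)oct-6-en-1-yl]-5-methoxy-4,4-dimethyl-2-(3-methylbut-2-en-1-yl)cyclohex-5-ene-1,3-dione | COC1=CC(=O)[C@](CC=C(C)C)(C[C@@H](O)[C@@](C)(O[Si](CC)(CC)CC)CCC=C(C)C)C(=O)C1(C)C
F6 | step 7 | triethylsilyl ether of 14 | O=C1C=C2O[C@@H]([C@@](C)(O[Si](CC)(CC)CC)CCC=C(C)C)C[C@]2(CC=C(C)C)C(=O)C1(C)C
F7 | step 10 | acetonide of 13, (2S)-5-methoxy-4,4-dimethyl-2-(3-methylbut-2-en-1-yl)-2-{[(4R,5S)-2,2,5-trimethyl-5-(4-methylpent-3-en-1-yl)-1,3-dioxolan-4-yl]methyl}cyclohex-5-ene-1,3-dione | COC1=CC(=O)[C@](CC=C(C)C)(C[C@H]2OC(C)(C)O[C@@]2(C)CCC=C(C)C)C(=O)C1(C)C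
F8 | step 10 | acetonide-protected cyclohexane-1,3,5-trione (F7 without the enol ether methyl) | O=C1CC(=O)[C@](CC=C(C)C)(C[C@H]2OC(C)(C)O[C@@]2(C)CCC=C(C)C)C(=O)C1(C)C
F9 | step 10 | 2-[(2R)-2-methylbutanoyl] derivative of F8 (acyl group on the carbon between the two enolizable carbonyls) | CC[C@@H](C)C(=O)C1C(=O)[C@](CC=C(C)C)(C[C@H]2OC(C)(C)O[C@@]2(C)CCC=C(C)C)C(=O)C(C)(C)C1=O
F10 | step 8 | secondary methanesulfonate of 13 | COC1=CC(=O)[C@](CC=C(C)C)(C[C@@H](OS(C)(=O)=O)[C@@](C)(O)CCC=C(C)C)C(=O)C1(C)C
F11 | step 8 | (2S)-5-methoxy-4,4-dimethyl-2-(3-methylbut-2-en-1-yl)-2-{[(2S,3S)-3-methyl-3-(4-methylpent-3-en-1-yl)oxiran-2-yl]methyl}cyclohex-5-ene-1,3-dione | COC1=CC(=O)[C@](CC=C(C)C)(C[C@@H]2O[C@@]2(C)CCC=C(C)C)C(=O)C1(C)C
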